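Assumption: the SMILES is read as epicatechin-(4β→6)-epicatechin-(4β→6)-epicatechin. All three units are 2R,3R (2,3-cis). Both interflavan carbons are 4S (4β, 3,4-trans), and both bonds end at C6.

## Retrosynthetic overview
- Rings: none is built. All nine rings and every C2/C3 stereocentre come from (−)-epicatechin 1. It is carried as tetra-O-benzyl ether 2 and then 8-bromide 3, in which C8 is blocked and C6 is the only free ring A carbon.
- Key disconnection: the C4–O bond of the 4β-alkoxy ether 4, made from a C4–H of 3 by dehydrogenative etherification. This is the only oxidation in the route, and 4 supplies both the middle and the upper unit.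
- Interflavan bonds: ionising the C4–O bond of 4 gives C4–C6 coupling with 3 (dimer 5). A second ionisation couples 4 with C6 of the upper unit of 5 (trimer 6). Assembly order is lower, middle, upper.
- Last step: one hydrogenolysis removes twelve benzyl groups and three bromines, taking 6 to target 7.

## Route

Step 1
Reactants: 1 (−)-epicatechin
Product: 2 5,7,3',4'-tetra-O-benzyl-(−)-epicatechin (2R,3R, free 3-OH)
Conditions: BnBr (4.4 equiv), K2CO3 (5 equiv), DMF, argon, 0 °C to rt
Reagents that add atoms: benzyl bromide, BrCc1ccccc1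
Why: Williamson ether synthesis; K2CO3 deprotonates only the four phenols, so the secondary 3-OH stays free, and the mild base at or below room temperature under argon avoids C2 epimerisation, so 2R,3R is carried through.

Step 2
Reactants: 2 5,7,3',4'-tetra-O-benzyl-(−)-epicatechin
Product: 3 8-bromo-5,7,3',4'-tetra-O-benzyl-(−)-epicatechin (2R,3R)
Conditions: NBS (1.0 equiv), CH2Cl2, −78 °C to rt
Reagents that add atoms: N-bromosuccinimide, O=C1CCC(=O)N1Br
Why: Electrophilic aromatic bromination; ring A is the most electron-rich arene and C8 (next to O1 and one OBn) is less hindered than C6 (between two OBn), so one equivalent gives the 8-bromide without touching a stereocentre.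

Step 3
Reactants: 3 8-bromo-5,7,3',4'-tetra-O-benzyl-(−)-epicatechin
Product: 4 8-bromo-5,7,3',4'-tetra-O-benzyl-4β-(2-ethoxyethoxy)-(−)-epicatechin (2,3-cis, 3,4-trans, free 3-OH)
Conditions: 2,3-dichloro-5,6-dicyano-1,4-benzoquinone (DDQ, 0.15 equiv), activated MnO2 (6 equiv), HOCH2CH2OEt (5 equiv), 4 Å molecular sieves, CH2Cl2/MeNO2 4:1, rt
Reagents that add atoms: 2-ethoxyethanol, CCOCCO
Why: Proposed new method: quinone-catalysed dehydrogenative C4–H/O–H coupling on a ring A brominated flavan-3-ol; DDQ forms a charge-transfer complex with the trioxygenated ring A and abstracts hydride from C4, the only C–H whose cation is stabilised by O1, O5 and O7 (C2–H and the ArOCH2Ph groups are poorer hydride donors), 2-ethoxyethanol captures the cation from the β face, anti to the pseudo-axial 3-OH and the 2-aryl group, which sets the 4β C–O stereocentre, and MnO2 re-oxidises the hydroquinone so that both the oxidant and the acidic hydroquinone stay at low concentration, which should curb over-oxidation to the 4-ketone and C6 self-alkylation while the sieves remove the water formed; the closest known reaction types are the stoichiometric DDQ/alcohol C4 etherification of non-brominated O-benzyl flavan-3-ols and the DDQ-catalysed, MnO2-driven oxidative C–H functionalisation of benzylic ethers.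

Step 4
Reactants: 3 8-bromo-5,7,3',4'-tetra-O-benzyl-(−)-epicatechin (4.0 equiv, excess recovered); 4 8-bromo-5,7,3',4'-tetra-O-benzyl-4β-(2-ethoxyethoxy)-(−)-epicatechin (1.0 equiv)
Product: 5 [8-bromo-5,7,3',4'-tetra-O-benzyl-epicatechin]-(4β→6)-[8-bromo-5,7,3',4'-tetra-O-benzyl-epicatechin]
Conditions: Me3SiOSO2CF3 (0.2 equiv), CH2Cl2, 4 added over 1 h, −78 to −30 °C; Et3N quench
Reagents that add atoms: none
Why: SN1 Friedel–Crafts benzylic arylation; acid ionises the C4–O bond of 4 and C6 of 3 (its only free ring A carbon) attacks from the β face anti to the 3-OH, which sets the new C4 stereocentre as 4β (3,4-trans), while the fourfold excess of 3 and slow addition of 4 suppress self-alkylation of 4.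

Step 5
Reactants: 5 the (4β→6) dimer (2.0 equiv, excess recovered); 4 8-bromo-5,7,3',4'-tetra-O-benzyl-4β-(2-ethoxyethoxy)-(−)-epicatechin (1.0 equiv)
Product: 6 [8-bromo-5,7,3',4'-tetra-O-benzyl-epicatechin]-(4β→6)-[8-bromo-5,7,3',4'-tetra-O-benzyl-epicatechin]-(4β→6)-[8-bromo-5,7,3',4'-tetra-O-benzyl-epicatechin]
Conditions: Me3SiOSO2CF3 (0.2 equiv), CH2Cl2, 4 added by syringe pump over 2 h, −78 to −30 °C; Et3N quench
Reagents that add atoms: none
Why: The same SN1 Friedel–Crafts arylation; the only unsubstituted ring A carbon of 5 is C6 of its upper unit, so regiochemistry is fixed, β-face attack again gives 4β, and with equal reactivity of all free C6 sites a 2:1 ratio should put about 60% of 4 into 6 with little tetramer.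

Step 6
Reactants: 6 the dodeca-O-benzyl tribromo trimer
Product: 7 epicatechin-(4β→6)-epicatechin-(4β→6)-epicatechin (target)
Conditions: H2 (1 atm), Pd(OH)2/C (20 wt %), NaOAc (3.3 equiv), THF/MeOH/H2O 20:20:1, rt; filter, Sephadex LH-20, freeze-dry
Reagents that add atoms: none
Why: Catalytic hydrogenolysis with hydrodehalogenation; all twelve ArO–CH2Ph bonds and the three aryl C–Br bonds are cleaved in one operation, and sodium acetate buffers the HBr so that the acid-labile interflavan bonds and all eight stereocentres stay intact.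

## Compound list
1 | (−)-epicatechin, (2R,3R)-2-(3,4-dihydroxyphenyl)chromane-3,5,7-triol | Oc1cc(O)c2c(c1)O[C@H](c1ccc(O)c(O)c1)[C@H](O)C2 | starting material
2 | 5,7,3',4'-tetra-O-benzyl-(−)-epicatechin | c4ccccc4COc1cc(OCc4ccccc4)c2c(c1)O[C@H](c5ccc(OCc4ccccc4)c(OCc4ccccc4)c5)[C@H](O)C2 | intermediate
3 | 8-bromo-5,7,3',4'-tetra-O-benzyl-(−)-epicatechin | c4ccccc4COc1cc(OCc4ccccc4)c2c(c1Br)O[C@H](c5ccc(OCc4ccccc4)c(OCc4ccccc4)c5)[C@H](O)C2 | intermediate
4 | 8-bromo-5,7,3',4'-tetra-O-benzyl-4β-(2-ethoxyethoxy)-(−)-epicatechin | c4ccccc4COc1cc(OCc4ccccc4)c2c(c1Br)O[C@H](c5ccc(OCc4ccccc4)c(OCc4ccccc4)c5)[C@H](O)[C@H]2OCCOCC | intermediate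
5 | octa-O-benzyl-8,8-dibromo epicatechin-(4β→6)-epicatechin | c4ccccc4COc1cc(OCc4ccccc4)c2c(c1Br)O[C@H](c5ccc(OCc4ccccc4)c(OCc4ccccc4)c5)[C@H](O)[C@H]2c1c(OCc4ccccc4)c(Br)c3c(c1OCc4ccccc4)C[C@@H](O)[C@@H](c5ccc(OCc4ccccc4)c(OCc4ccccc4)c5)O3 | intermediate
6 | dodeca-O-benzyl-8,8,8-tribromo epicatechin-(4β→6)-epicatechin-(4β→6)-epicatechin | c4ccccc4COc1cc(OCc4ccccc4)c2c(c1Br)O[C@H](c5ccc(OCc4ccccc4)c(OCc4ccccc4)c5)[C@H](O)[C@H]2c1c(OCc4ccccc4)c(Br)c2c(c1OCc4ccccc4)[C@H](c1c(OCc4ccccc4)c(Br)c3c(c1OCc4ccccc4)C[C@@H](O)[C@@H](c5ccc(OCc4ccccc4)c(OCc4ccccc4)c5)O3)[C@@H](O)[C@@H](c5ccc(OCc4ccccc4)c(OCc4ccccc4)c5)O2 | intermediate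
7 | epicatechin-(4β→6)-epicatechin-(4β→6)-epicatechin, CNP0163146.2 | Oc1cc(O)c2c(c1)O[C@H](c1ccc(O)c(O)c1)[C@H](O)[C@H]2c1c(O)cc2c(c1O)[C@H](c1c(O)cc3c(c1O)C[C@@H](O)[C@@H](c1ccc(O)c(O)c1)O3)[C@@H](O)[C@@H](c1ccc(O)c(O)c1)O2 | target

Total step count: 6. Longest linear sequence: 6 (1 to 2 to 3 to 4 to 5 to 6 to 7).

## Steps most likely to fail

**Step 3 (the proposed new step).**
- Risks: slow turnover of the quinone on MnO2, capture of the cation by the water formed, and over-oxidation of 4.
- The fallback sets out from 2 and comes back at 4. It uses known chemistry and reverses the order of oxidation and bromination.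
- Compound 2 is treated with stoichiometric DDQ (2 equiv) and excess 2-ethoxyethanol in CH2Cl2 at rt. This gives 5,7,3',4'-tetra-O-benzyl-4β-(2-ethoxyethoxy)-(−)-epicatechin F1.
- F1 is then brominated at C8 with NBS (1.0 equiv) in CH2Cl2 at −78 °C to give 4.

**Step 5.**
- Risks: the free C6 of product 6 and of 4 itself compete with 5, giving tetramer and self-alkylation, and the C6 site is hindered.
- The fallback sets out from 4 (together with 5) and comes back at 7. It replaces control by stoichiometry with a capped electrophile.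
- Compound 4 is brominated at C6 with NBS (1.05 equiv) in CH2Cl2 at −40 to 0 °C. This gives 6,8-dibromo-5,7,3',4'-tetra-O-benzyl-4β-(2-ethoxyethoxy)-(−)-epicatechin F2, which has no nucleophilic ring A carbon left.
- F2 (1.2 equiv) is coupled with 5 (1.0 equiv) under Me3SiOSO2CF3 catalysis. This gives the dodeca-O-benzyl tetrabromo trimer F3, which cannot grow further.
- F3 is hydrogenolysed under the step 6 conditions with 4.4 equiv NaOAc to give 7.

**Step 6.**
- Risks: bromide poisons the palladium surface, debromination is incomplete, or local HBr cleaves an interflavan bond.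
- The fallback sets out from 6 and comes back at 7. It separates the two tasks.
- Compound 6 is treated with n-BuLi (7 equiv) in THF at −78 °C, which deprotonates the three OH groups and effects bromine–lithium exchange at the three C8 positions. A water quench gives the bromine-free dodeca-O-benzyl epicatechin-(4β→6)-epicatechin-(4β→6)-epicatechin F4.
- F4 is debenzylated with H2 and Pd(OH)2/C in THF/MeOH/H2O, with no halide or acid present, to give 7.

## Further compounds
F1 | step 3 | 5,7,3',4'-tetra-O-benzyl-4β-(2-ethoxyethoxy)-(−)-epicatechin | c4ccccc4COc1cc(OCc4ccccc4)c2c(c1)O[C@H](c5ccc(OCc4ccccc4)c(OCc4ccccc4)c5)[C@H](O)[C@H]2OCCOCC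
F2 | step 5 | 6,8-dibromo-5,7,3',4'-tetra-O-benzyl-4β-(2-ethoxyethoxy)-(−)-epicatechin | c4ccccc4COc1c(Br)c(OCc4ccccc4)c2c(c1Br)O[C@H](c5ccc(OCc4ccccc4)c(OCc4ccccc4)c5)[C@H](O)[C@H]2OCCOCC
F3 | step 5 | dodeca-O-benzyl tetrabromo trimer (upper unit 6,8-dibromo, middle and lower units 8-bromo), both bonds 4β→6 | c4ccccc4COc1c(Br)c(OCc4ccccc4)c2c(c1Br)O[C@H](c5ccc(OCc4ccccc4)c(OCc4ccccc4)c5)[C@H](O)[C@H]2c1c(OCc4ccccc4)c(Br)c2c(c1OCc4ccccc4)[C@H](c1c(OCc4ccccc4)c(Br)c3c(c1OCc4ccccc4)C[C@@H](O)[C@@H](c5ccc(OCc4ccccc4)c(OCc4ccccc4)c5)O3)[C@@H](O)[C@@H](c5ccc(OCc4ccccc4)c(OCc4ccccc4)c5)O2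
F4 | step 6 | dodeca-O-benzyl epicatechin-(4β→6)-epicatechin-(4β→6)-epicatechin | c4ccccc4COc1cc(OCc4ccccc4)c2c(c1)O[C@H](c5ccc(OCc4ccccc4)c(OCc4ccccc4)c5)[C@H](O)[C@H]2c1c(OCc4ccccc4)cc2c(c1OCc4ccccc4)[C@H](c1c(OCc4ccccc4)cc3c(c1OCc4ccccc4)C[C@@H](O)[C@@H](c5ccc(OCc4ccccc4)c(OCc4ccccc4)c5)O3)[C@@H](O)[C@@H](c5ccc(OCc4ccccc4)c(OCc4ccccc4)c5)O2
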